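**Retrosynthetic overview**
1. Target 14 ⇐ mesylate 12: one photochemical step makes C3–C1′ (1,2-shift of ring B onto the glycidate-derived carbon, with inversion) and C4–C4a (arene capture of the acylium ion), closing the pyranone ring. This is the only ring formed; both benzene rings are bought.
2. 12 ⇐ hydroxy ketone 11 ⇐ hydroxy ester 6 + aryl bromide 8 (ring B–C(=O) bond by one-pot Weinreb ketone synthesis).
3. 6 ⇐ phenol 4 + methyl (R)-glycidate 5 (O1–C2 bond; source of the only stereocentre).
4. 4 ⇐ 4-bromo-3-methoxyphenol 1 + prenyl bromide 2 (C6–prenyl bond).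

Assumption: methyl (R)-glycidate (made from L-serine), 4-bromo-3-methoxyphenol and 2-bromo-5-methoxyphenol are taken as commercial.

**Step 1**
Reactants: 1 4-bromo-3-methoxyphenol; 2 1-bromo-3-methylbut-2-ene (prenyl bromide)
Product: 4 3-methoxy-4-(3-methylbut-2-en-1-yl)phenol, via dilithiated phenolate 3 (not isolated)
Conditions: n-BuLi (2.2 equiv), THF, −78 → −20 °C; CuBr·SMe2 (10 mol %), 2 (1.3 equiv), −78 → 0 °C; 1 M HCl
Reagents that add atoms: none
Why: Deprotonation and bromine–lithium exchange give a C-nucleophilic aryllithium that is allylated at the primary carbon of prenyl bromide (copper-catalysed SN2 allylation), while the lithium phenolate oxygen stays unreactive in cold THF.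

**Step 2**
Reactants: 4 3-methoxy-4-(3-methylbut-2-en-1-yl)phenol; 5 methyl (2R)-oxirane-2-carboxylate
Product: 6 methyl (2R)-2-hydroxy-3-[3-methoxy-4-(3-methylbut-2-en-1-yl)phenoxy]propanoate
Conditions: CsF (0.2 equiv), DMF, 50 °C
Reagents that add atoms: none
Why: Base-catalysed SN2 opening of the glycidic ester by the phenolate at the unsubstituted C3 leaves the C2–O bond untouched, so the bought (R) centre is carried over unchanged; the phenol is more acidic than the product alcohol, so the base turns over.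

**Step 3**
Reactants: 7 2-bromo-5-methoxyphenol
Product: 8 (2-bromo-5-methoxyphenoxy)tri(propan-2-yl)silane
Conditions: TIPSCl (1.1 equiv), imidazole (2 equiv), DMF, rt
Reagents that add atoms: chlorotri(propan-2-yl)silane (TIPSCl), CC(C)[Si](Cl)(C(C)C)C(C)C
Why: Standard O-silylation; TIPS has no abstractable O–CH hydrogens for the later photolysis, resists the 1,3 O→C silyl shift in the ortho-lithiated species, and comes off with buffered fluoride.

**Step 4**
Reactants: 6 methyl (2R)-2-hydroxy-3-[3-methoxy-4-(3-methylbut-2-en-1-yl)phenoxy]propanoate; 8 (2-bromo-5-methoxyphenoxy)tri(propan-2-yl)silane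
Product: 11 (2R)-2-hydroxy-3-[3-methoxy-4-(3-methylbut-2-en-1-yl)phenoxy]-1-{4-methoxy-2-[tri(propan-2-yl)silyloxy]phenyl}propan-1-one, via Weinreb amide 9 (not isolated), via aryllithium 10 (not isolated)
Conditions: flask A: 6, MeNH(OMe)·HCl (1.5 equiv), i-PrMgCl (4.1 equiv), THF, −20 °C; flask B: 8 (2.0 equiv), n-BuLi (2.0 equiv), THF, −78 °C; B into A, −78 → −20 °C; cold 1 M HCl
Reagents that add atoms: N,O-dimethylhydroxylamine hydrochloride, CNOC.Cl (its atoms stay in intermediate 9 only)
Why: One-pot Weinreb ketone synthesis in which the magnesium amide converts the ester into the N-methoxy-N-methylamide and the chelated tetrahedral adduct with the aryllithium stops at the ketone stage; the α-alkoxide blocks enolisation, so the stereocentre is untouched.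

**Step 5**
Reactants: 11 (2R)-2-hydroxy-3-[3-methoxy-4-(3-methylbut-2-en-1-yl)phenoxy]-1-{4-methoxy-2-[tri(propan-2-yl)silyloxy]phenyl}propan-1-one
Product: 12 (2R)-3-[3-methoxy-4-(3-methylbut-2-en-1-yl)phenoxy]-1-{4-methoxy-2-[tri(propan-2-yl)silyloxy]phenyl}-1-oxopropan-2-yl methanesulfonate
Conditions: MsCl (1.3 equiv), Et3N (1.5 equiv), CH2Cl2, −40 °C, 30 min; pH 7 buffer
Reagents that add atoms: methanesulfonyl chloride, CS(=O)(=O)Cl
Why: O-sulfonylation of the secondary alcohol breaks no bond at the stereocentre (retention), and the low temperature and short time suppress enolisation and β-elimination of the aryloxide.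

**Step 6**
Reactants: 12 (2R)-3-[3-methoxy-4-(3-methylbut-2-en-1-yl)phenoxy]-1-{4-methoxy-2-[tri(propan-2-yl)silyloxy]phenyl}-1-oxopropan-2-yl methanesulfonate
Product: 14 (3S)-3-(2-hydroxy-4-methoxyphenyl)-7-methoxy-6-(3-methylbut-2-en-1-yl)-2,3-dihydro-4H-chromen-4-one, via silyl-protected isoflavanone 13 (not isolated)
Conditions: hν (310 nm, flow coil), HFIP/CH2Cl2 4:1 (5 mM), 2,6-di-tert-butyl-4-methylpyridine (1.2 equiv), 0 °C, Ar; evaporate; TBAF/AcOH (1.2/2.0 equiv), THF, 0 °C
Reagents that add atoms: none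
Why: Proposed new method: a photo-Favorskii-type 1,2-aryl shift terminated by arene capture, in which excitation of the 2,4-dioxygenated aryl ketone ionises the α-C–OMs bond while the electron-rich ring bridges Cα anti to the leaving mesylate (so the glycidate-derived carbon is inverted, R → S, and becomes C3 carrying ring B), the aryl-bridged cyclopropanone-type cation opens to the acylium ion, and in ionising, non-nucleophilic HFIP this is trapped by the tethered aryl ether carbon para to OMe (six-ring Friedel–Crafts acylation, C4–C4a) before α-deprotonation to a ketene could erase the stereocentre; the closest known reaction types are the photochemical 1,2-aryl migration of α-halo or α-acyloxy aryl ketones to arylacetic and 2-arylpropanoic acids with water or alcohol capture and the thermal invertive aryl shift of α-sulfonyloxy ketals, and the buffered fluoride then only cleaves the aryl silyl ether.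

**Compound list**
1 | 4-bromo-3-methoxyphenol | COc1cc(O)ccc1Br | starting material
2 | 1-bromo-3-methylbut-2-ene (prenyl bromide) | CC(C)=CCBr | starting material
3 | lithium 4-lithio-3-methoxyphenolate | [Li]Oc1ccc([Li])c(OC)c1 | intermediate (not isolated)
4 | 3-methoxy-4-(3-methylbut-2-en-1-yl)phenol | COc1cc(O)ccc1CC=C(C)C | intermediate
5 | methyl (2R)-oxirane-2-carboxylate (methyl (R)-glycidate) | COC(=O)[C@H]1CO1 | starting material
6 | methyl (2R)-2-hydroxy-3-[3-methoxy-4-(3-methylbut-2-en-1-yl)phenoxy]propanoate | COC(=O)[C@H](O)COc1ccc(CC=C(C)C)c(OC)c1 | intermediate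
7 | 2-bromo-5-methoxyphenol | COc1ccc(Br)c(O)c1 | starting material
8 | (2-bromo-5-methoxyphenoxy)tri(propan-2-yl)silane | COc1ccc(Br)c(O[Si](C(C)C)(C(C)C)C(C)C)c1 | intermediate
9 | (2R)-2-hydroxy-N-methoxy-3-[3-methoxy-4-(3-methylbut-2-en-1-yl)phenoxy]-N-methylpropanamide (present as its chloromagnesium alkoxide) | CON(C)C(=O)[C@H](O)COc1ccc(CC=C(C)C)c(OC)c1 | intermediate (not isolated)
10 | {4-methoxy-2-[tri(propan-2-yl)silyloxy]phenyl}lithium | COc1ccc([Li])c(O[Si](C(C)C)(C(C)C)C(C)C)c1 | intermediate (not isolated)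
11 | (2R)-2-hydroxy-3-[3-methoxy-4-(3-methylbut-2-en-1-yl)phenoxy]-1-{4-methoxy-2-[tri(propan-2-yl)silyloxy]phenyl}propan-1-one | COc1ccc(C(=O)[C@H](O)COc2ccc(CC=C(C)C)c(OC)c2)c(O[Si](C(C)C)(C(C)C)C(C)C)c1 | intermediate
12 | (2R)-3-[3-methoxy-4-(3-methylbut-2-en-1-yl)phenoxy]-1-{4-methoxy-2-[tri(propan-2-yl)silyloxy]phenyl}-1-oxopropan-2-yl methanesulfonate | COc1ccc(C(=O)[C@H](OS(C)(=O)=O)COc2ccc(CC=C(C)C)c(OC)c2)c(O[Si](C(C)C)(C(C)C)C(C)C)c1 | intermediate
13 | (3S)-7-methoxy-3-{4-methoxy-2-[tri(propan-2-yl)silyloxy]phenyl}-6-(3-methylbut-2-en-1-yl)-2,3-dihydro-4H-chromen-4-one | COc1ccc([C@H]2COc3cc(OC)c(CC=C(C)C)cc3C2=O)c(O[Si](C(C)C)(C(C)C)C(C)C)c1 | intermediate (not isolated)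
14 | (3S)-3-(2-hydroxy-4-methoxyphenyl)-7-methoxy-6-(3-methylbut-2-en-1-yl)-2,3-dihydro-4H-chromen-4-one | COc1ccc([C@H]2COc3cc(OC)c(CC=C(C)C)cc3C2=O)c(O)c1 | target

**Step count and risks**
Total: 6 steps. Longest linear sequence: 5 steps (1, 2, 4, 5, 6); step 3 is the side branch. Step 5 also needs care (cold, short, neutral work-up) but is ranked below the three that follow.

Risk 1, step 6 (the proposed photochemical aryl shift and acylium capture). Possible failures are loss of ee through a ketene, attack of the ortho silyloxy oxygen on Cα to give a benzofuranone, photoreduction of the C–OMs bond, charge-transfer quenching by the aryl ether, and secondary photolysis of the product. The fallback uses known thermal chemistry and sets out from 12. Ketalisation with HC(OMe)3/MeOH/cat. TsOH at 45 °C gives the α-mesyloxy dimethyl ketal F1. Heating F1 with CaCO3 in MeOH/H2O 7:3 at reflux triggers the established invertive 1,2-aryl shift of α-sulfonyloxy ketals and gives the methyl ester F2. Me3SnOH in 1,2-dichloroethane at 70 °C cleaves the ester without base-induced β-elimination to the carboxylic acid F3. (COCl)2/cat. DMF in CH2Cl2 at 0 °C gives the acid chloride F4, which is cyclised without base by intramolecular Friedel–Crafts acylation in HFIP at rt. This rejoins the route at 13, just before the fluoride treatment.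

Risk 2, step 4 (one-pot Weinreb formation and addition of a hindered ortho-silyloxy aryllithium to an unprotected α-hydroxy amide; possible silyl migration in 10 or incomplete addition). The fallback sets out from 6 and builds the ketone by aldehyde addition and oxidation instead. TBSCl/imidazole gives the silyl ether ester F5. DIBAL-H in CH2Cl2 at −78 °C gives the aldehyde F6. Addition of aryllithium 10 in THF at −78 °C gives the carbinol F7, as a mixture at the new carbinol carbon, which does not matter. Dess–Martin periodinane/NaHCO3 gives the α-silyloxy ketone F8. 1 % HCl in MeOH at 0 °C removes the alkyl TBS group while the acid-stable aryl TIPS ether stays, and the route is rejoined at 11.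

Risk 3, step 2 (base-catalysed opening of the glycidic ester; ester exchange or oligomerisation may compete). The fallback sets out from 4 and uses (S)-glycidol (OC[C@H]1CO1) as the chiral building block. Heating 4 with (S)-glycidol and cat. Et3N in EtOH at 80 °C gives the diol F9. TEMPO (cat.)/PhI(OAc)2 in MeCN/H2O oxidises only the primary alcohol and gives the hydroxy acid F10. TMSCHN2 in MeOH/toluene gives the methyl ester and rejoins the route at 6.

**Further compounds**
F1 | step 6 | (2R)-1,1-dimethoxy-3-[3-methoxy-4-(3-methylbut-2-en-1-yl)phenoxy]-1-{4-methoxy-2-[tri(propan-2-yl)silyloxy]phenyl}propan-2-yl methanesulfonate | COc1ccc(C(OC)(OC)[C@H](OS(C)(=O)=O)COc2ccc(CC=C(C)C)c(OC)c2)c(O[Si](C(C)C)(C(C)C)C(C)C)c1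
F2 | step 6 | methyl (2S)-3-[3-methoxy-4-(3-methylbut-2-en-1-yl)phenoxy]-2-{4-methoxy-2-[tri(propan-2-yl)silyloxy]phenyl}propanoate | COC(=O)[C@@H](c1ccc(OC)cc1O[Si](C(C)C)(C(C)C)C(C)C)COc1ccc(CC=C(C)C)c(OC)c1
F3 | step 6 | (2S)-3-[3-methoxy-4-(3-methylbut-2-en-1-yl)phenoxy]-2-{4-methoxy-2-[tri(propan-2-yl)silyloxy]phenyl}propanoic acid | OC(=O)[C@@H](c1ccc(OC)cc1O[Si](C(C)C)(C(C)C)C(C)C)COc1ccc(CC=C(C)C)c(OC)c1
F4 | step 6 | (2S)-3-[3-methoxy-4-(3-methylbut-2-en-1-yl)phenoxy]-2-{4-methoxy-2-[tri(propan-2-yl)silyloxy]phenyl}propanoyl chloride | ClC(=O)[C@@H](c1ccc(OC)cc1O[Si](C(C)C)(C(C)C)C(C)C)COc1ccc(CC=C(C)C)c(OC)c1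
F5 | step 4 | methyl (2R)-2-[tert-butyl(dimethyl)silyloxy]-3-[3-methoxy-4-(3-methylbut-2-en-1-yl)phenoxy]propanoate | COC(=O)[C@H](O[Si](C)(C)C(C)(C)C)COc1ccc(CC=C(C)C)c(OC)c1
F6 | step 4 | (2R)-2-[tert-butyl(dimethyl)silyloxy]-3-[3-methoxy-4-(3-methylbut-2-en-1-yl)phenoxy]propanal | O=C[C@H](O[Si](C)(C)C(C)(C)C)COc1ccc(CC=C(C)C)c(OC)c1
F7 | step 4 | (1RS,2R)-2-[tert-butyl(dimethyl)silyloxy]-3-[3-methoxy-4-(3-methylbut-2-en-1-yl)phenoxy]-1-{4-methoxy-2-[tri(propan-2-yl)silyloxy]phenyl}propan-1-ol | COc1ccc(C(O)[C@H](O[Si](C)(C)C(C)(C)C)COc2ccc(CC=C(C)C)c(OC)c2)c(O[Si](C(C)C)(C(C)C)C(C)C)c1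
F8 | step 4 | (2R)-2-[tert-butyl(dimethyl)silyloxy]-3-[3-methoxy-4-(3-methylbut-2-en-1-yl)phenoxy]-1-{4-methoxy-2-[tri(propan-2-yl)silyloxy]phenyl}propan-1-one | COc1ccc(C(=O)[C@H](O[Si](C)(C)C(C)(C)C)COc2ccc(CC=C(C)C)c(OC)c2)c(O[Si](C(C)C)(C(C)C)C(C)C)c1
F9 | step 2 | (2S)-3-[3-methoxy-4-(3-methylbut-2-en-1-yl)phenoxy]propane-1,2-diol | OC[C@H](O)COc1ccc(CC=C(C)C)c(OC)c1
F10 | step 2 | (2R)-2-hydroxy-3-[3-methoxy-4-(3-methylbut-2-en-1-yl)phenoxy]propanoic acid | OC(=O)[C@H](O)COc1ccc(CC=C(C)C)c(OC)c1
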